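## Retrosynthetic overview

1. Target 24 comes from benzofuran ester 19: the C3 formyl group from the methyl ester, the C4 phenol from its methyl ether (magnesium chelate between formyl oxygen and C4 oxygen), the ring-B phenols from benzyl ethers, the side-chain alcohol from a silyl ether.
2. Key disconnection: O1–C7a and C3–C3a, the two bonds from ring A to the furan, are cut together to give aryne 17 and iodonium ylide 16. The strategy rests on one feature: C7a (bearing O1) and C3a (bearing C3) are adjacent ring-A carbons, and C3a lies next to the C4 oxygen, which polarises an aryne spanning C3a–C7a.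
3. Aryne precursor 12 comes from the symmetric phenol 4 (carbamate-directed ortho-silylation, then triflate), itself from aldehyde 1; ylide 16 comes from 2,4-dihydroxyacetophenone 13.
4. Ring order: rings A and B are bought as benzenes; the furan ring is the only ring formed (step 11).

Key step: step 11

Remark: the target has no stereocentre; phenol numbering is used for 1–12 and benzofuran numbering for 19–24.

## Route

Step 1
Reactants: 1 4-hydroxy-2,6-dimethoxybenzaldehyde
Product: 2 methyl (E)-3-(4-hydroxy-2,6-dimethoxyphenyl)prop-2-enoate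
Conditions: Ph3P=CHCO2Me (1.5 equiv.), toluene, 110 °C
Reagents that add atoms: methyl (triphenylphosphoranylidene)acetate, COC(=O)C=P(c1ccccc1)(c1ccccc1)c1ccccc1
Why: Wittig olefination with a stabilised ylide, which is too weakly basic to deprotonate the phenol in toluene, should give the E cinnamate; the geometry is erased in step 2.

Step 2
Reactants: 2 methyl (E)-3-(4-hydroxy-2,6-dimethoxyphenyl)prop-2-enoate
Product: 3 methyl 3-(4-hydroxy-2,6-dimethoxyphenyl)propanoate
Conditions: H2 (1 atm), 10% Pd/C, EtOAc/MeOH, rt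
Reagents that add atoms: none
Why: Catalytic hydrogenation of the conjugated alkene over Pd/C leaves the arene, ester and phenol untouched.

Step 3
Reactants: 3 methyl 3-(4-hydroxy-2,6-dimethoxyphenyl)propanoate
Product: 4 4-(3-hydroxy-3-methylbutyl)-3,5-dimethoxyphenol
Conditions: MeMgBr (4 equiv.), THF, 0 °C → rt; aq. NH4Cl
Reagents that add atoms: methylmagnesium bromide, C[Mg]Br
Why: Double Grignard addition to the ester, after one equivalent is spent on the phenol, should give the tertiary alcohol.

Step 4
Reactants: 4 4-(3-hydroxy-3-methylbutyl)-3,5-dimethoxyphenol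
Product: 5 4-(3-hydroxy-3-methylbutyl)-3,5-dimethoxyphenyl N-isopropylcarbamate
Conditions: i-PrNCO (1.2 equiv.), Et3N (0.2 equiv.), CH2Cl2, rt
Reagents that add atoms: isopropyl isocyanate, CC(C)N=C=O
Why: Base-catalysed carbamoylation (addition of the phenol to the isocyanate) is far faster than addition of the hindered tertiary alcohol, so only the aryl carbamate should form.

Step 5
Reactants: 5 4-(3-hydroxy-3-methylbutyl)-3,5-dimethoxyphenyl N-isopropylcarbamate
Product: 6 4-[3-(tert-butyldimethylsilyloxy)-3-methylbutyl]-3,5-dimethoxyphenyl N-isopropylcarbamate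
Conditions: TBSOTf (2 equiv.), 2,6-lutidine (3 equiv.), CH2Cl2, 0 °C → rt; aq. NaHCO3
Reagents that add atoms: tert-butyldimethylsilyl trifluoromethanesulfonate, CC(C)(C)[Si](C)(C)OS(=O)(=O)C(F)(F)F
Why: O-Silylation of a tertiary alcohol with a silyl triflate and a hindered base is reliable, and any N-silylated carbamate reverts to N–H on bicarbonate work-up.

Step 6
Reactants: 6 4-[3-(tert-butyldimethylsilyloxy)-3-methylbutyl]-3,5-dimethoxyphenyl N-isopropylcarbamate
Product: 10 4-[3-(tert-butyldimethylsilyloxy)-3-methylbutyl]-3,5-dimethoxy-2-(trimethylsilyl)phenyl N-isopropylcarbamate, via N-silyl carbamate 7 (not isolated), via aryllithium 8 (not isolated), via N-silyl arylsilane 9 (not isolated)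
Conditions: TMSOTf (1.1 equiv.), TMEDA, Et2O, 0 °C → rt; n-BuLi (2 equiv.), TMEDA, −78 °C; TMSCl (3 equiv.), −78 °C → rt; aq. NH4Cl
Reagents that add atoms: chlorotrimethylsilane, C[Si](C)(C)Cl; trimethylsilyl trifluoromethanesulfonate, C[Si](C)(C)OS(=O)(=O)C(F)(F)F (its silyl group is held only by 7, 8 and 9)
Why: Directed ortho-metalation: in situ N-silylation makes the carbamate a stable directing group, n-BuLi/TMEDA removes the proton between carbamate and methoxy (the two ortho positions are equivalent by symmetry), TMSCl traps the aryllithium and work-up hydrolyses the N–Si bond.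

Step 7
Reactants: 10 4-[3-(tert-butyldimethylsilyloxy)-3-methylbutyl]-3,5-dimethoxy-2-(trimethylsilyl)phenyl N-isopropylcarbamate
Product: 12 4-[3-(tert-butyldimethylsilyloxy)-3-methylbutyl]-3,5-dimethoxy-2-(trimethylsilyl)phenyl trifluoromethanesulfonate, via silylphenol 11 (not isolated)
Conditions: Et2NH (1.5 equiv.), DBU (1.5 equiv.), MeCN, 40 °C; then PhNTf2 (1.5 equiv.), rt
Reagents that add atoms: N-phenylbis(trifluoromethanesulfonimide), O=S(=O)(N(c1ccccc1)S(=O)(=O)C(F)(F)F)C(F)(F)F
Why: Base-induced carbamate cleavage (loss of isopropyl isocyanate, trapped by Et2NH as a urea) frees the phenoxide, which is O-triflated in the same pot; the basic medium avoids protodesilylation of the electron-rich arylsilane.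

Step 8
Reactants: 13 2,4-dihydroxyacetophenone
Product: 14 2,4-bis(benzyloxy)acetophenone
Conditions: BnBr (2.5 equiv.), K2CO3, DMF, 60 °C
Reagents that add atoms: benzyl bromide, BrCc1ccccc1
Why: Williamson etherification of both phenols; warm DMF is used because the hydrogen-bonded 2-OH reacts slowly.

Step 9
Reactants: 14 2,4-bis(benzyloxy)acetophenone
Product: 15 methyl 3-[2,4-bis(benzyloxy)phenyl]-3-oxopropanoate
Conditions: NaH (2.5 equiv.), (MeO)2CO (3 equiv.), THF, reflux; then 1 M aq. HCl, 0 °C
Reagents that add atoms: dimethyl carbonate, COC(=O)OC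
Why: Crossed Claisen condensation (C-acylation of the ketone enolate by dimethyl carbonate) is driven by deprotonation of the β-ketoester formed.

Step 10
Reactants: 15 methyl 3-[2,4-bis(benzyloxy)phenyl]-3-oxopropanoate
Product: 16 methyl 3-[2,4-bis(benzyloxy)phenyl]-3-oxo-2-(phenyliodonio)propanoate ylide
Conditions: PhI(OAc)2 (1.1 equiv.), KOH (2.5 equiv.), MeOH, 0 °C; kept cold and used promptly
Reagents that add atoms: (diacetoxyiodo)benzene, CC(=O)OI(OC(C)=O)c1ccccc1
Why: Iodonium ylide formation: the β-ketoester enolate displaces acetate from hypervalent iodine and a second deprotonation gives the ylide, the standard preparation for 1,3-dicarbonyl compounds.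

Step 11
Reactants: 12 4-[3-(tert-butyldimethylsilyloxy)-3-methylbutyl]-3,5-dimethoxy-2-(trimethylsilyl)phenyl trifluoromethanesulfonate; 16 methyl 3-[2,4-bis(benzyloxy)phenyl]-3-oxo-2-(phenyliodonio)propanoate ylide
Product: 19 methyl 2-[2,4-bis(benzyloxy)phenyl]-5-[3-(tert-butyldimethylsilyloxy)-3-methylbutyl]-4,6-dimethoxybenzofuran-3-carboxylate, via aryne 17 (not isolated), via aryl anion 18 (not isolated)
Conditions: 16 (1.5 equiv.), CsF (3 equiv.), MeCN, rt
Reagents that add atoms: none
Why: CsF removes the trimethylsilyl group of 12 and triflate leaves, giving aryne 17 with its triple bond across the future C3a–C7a. The ketone-derived enolate oxygen of 16 (its carbon is shielded by the phenyliodonio group and the ester oxygen is the poorer donor) adds to the aryne carbon remote from the flanking methoxy group, so the aryl anion of 18 sits at C3a beside that inductively withdrawing oxygen; this anion then attacks the alkenyliodonium unit, most likely at iodine to give a six-membered iodane that collapses by ligand coupling, forming C3–C3a and expelling iodobenzene. The closest known reaction type is the fluoride-mediated annulation of arynes with iodonium ylides of 1,3-dicarbonyl compounds to 3-acylbenzofurans, together with the O-capture of such ylides by electrophiles to give alkenyliodonium salts. The furan ring is closed as a five-membered ring by the C3–C3a bond after intermolecular formation of O1–C7a; no stereocentre is formed. The step needs oxygen on C7a and carbon on C3a: the C4 methoxy group (a 3-alkoxyaryne, buttressed by the C5 chain) directs the first nucleophile to C7a, and O-first addition of the ylide is what turns this preference into the required orientation.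

Step 12
Reactants: 19 methyl 2-[2,4-bis(benzyloxy)phenyl]-5-[3-(tert-butyldimethylsilyloxy)-3-methylbutyl]-4,6-dimethoxybenzofuran-3-carboxylate
Product: 20 {2-[2,4-bis(benzyloxy)phenyl]-5-[3-(tert-butyldimethylsilyloxy)-3-methylbutyl]-4,6-dimethoxybenzofuran-3-yl}methanol
Conditions: i-Bu2AlH (3 equiv.), CH2Cl2, −78 → 0 °C; aq. KNaC4H4O6
Reagents that add atoms: none
Why: Hydride reduction of the hindered, vinylogous-carbonate ester to the primary alcohol; benzyl and silyl ethers are inert.

Step 13
Reactants: 20 {2-[2,4-bis(benzyloxy)phenyl]-5-[3-(tert-butyldimethylsilyloxy)-3-methylbutyl]-4,6-dimethoxybenzofuran-3-yl}methanol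
Product: 21 2-[2,4-bis(benzyloxy)phenyl]-5-[3-(tert-butyldimethylsilyloxy)-3-methylbutyl]-4,6-dimethoxybenzofuran-3-carbaldehyde
Conditions: activated MnO2 (15 equiv.), CH2Cl2, rt
Reagents that add atoms: none
Why: MnO2 oxidation of a benzylic-type heteroaryl carbinol is neutral, which avoids acid-promoted ionisation of this electron-rich alcohol.

Step 14
Reactants: 21 2-[2,4-bis(benzyloxy)phenyl]-5-[3-(tert-butyldimethylsilyloxy)-3-methylbutyl]-4,6-dimethoxybenzofuran-3-carbaldehyde
Product: 22 2-[2,4-bis(benzyloxy)phenyl]-5-[3-(tert-butyldimethylsilyloxy)-3-methylbutyl]-4-hydroxy-6-methoxybenzofuran-3-carbaldehyde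
Conditions: MgI2·OEt2 (2 equiv.), toluene/Et2O, 60 °C; aq. NH4Cl
Reagents that add atoms: none
Why: Chelation-controlled demethylation: magnesium bridges the formyl oxygen and the C4 methoxy oxygen across the peri positions (a seven-membered chelate) and iodide removes that methyl by SN2, whereas the C6 methoxy, benzyl and silyl ethers have no carbonyl partner.

Step 15
Reactants: 22 2-[2,4-bis(benzyloxy)phenyl]-5-[3-(tert-butyldimethylsilyloxy)-3-methylbutyl]-4-hydroxy-6-methoxybenzofuran-3-carbaldehyde
Product: 23 5-[3-(tert-butyldimethylsilyloxy)-3-methylbutyl]-2-(2,4-dihydroxyphenyl)-4-hydroxy-6-methoxybenzofuran-3-carbaldehyde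
Conditions: H2 (1 atm), 10% Pd/C, EtOAc, rt, stopped at full debenzylation
Reagents that add atoms: none
Why: Catalytic hydrogenolysis of the two aryl benzyl ethers; the formyl group, a hydrogen-bonded vinylogous formate, and the tetrasubstituted furan double bond are expected to survive.

Step 16
Reactants: 23 5-[3-(tert-butyldimethylsilyloxy)-3-methylbutyl]-2-(2,4-dihydroxyphenyl)-4-hydroxy-6-methoxybenzofuran-3-carbaldehyde
Product: 24 2-(2,4-dihydroxyphenyl)-4-hydroxy-5-(3-hydroxy-3-methylbutyl)-6-methoxybenzofuran-3-carbaldehyde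
Conditions: HF·pyridine, pyridine, THF, 0 °C → rt
Reagents that add atoms: none
Why: Fluoride-mediated desilylation of the tertiary silyl ether in a buffered medium too weakly acidic to ionise the tertiary alcohol towards chroman closure onto the neighbouring C4 phenol.

## Compound list

1 | 4-hydroxy-2,6-dimethoxybenzaldehyde | COc1cc(O)cc(OC)c1C=O | starting material
2 | methyl (E)-3-(4-hydroxy-2,6-dimethoxyphenyl)prop-2-enoate | COC(=O)/C=C/c1c(OC)cc(O)cc1OC | intermediate
3 | methyl 3-(4-hydroxy-2,6-dimethoxyphenyl)propanoate | COC(=O)CCc1c(OC)cc(O)cc1OC | intermediate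
4 | 4-(3-hydroxy-3-methylbutyl)-3,5-dimethoxyphenol | COc1cc(O)cc(OC)c1CCC(C)(C)O | intermediate
5 | 4-(3-hydroxy-3-methylbutyl)-3,5-dimethoxyphenyl N-isopropylcarbamate | COc1cc(OC(=O)NC(C)C)cc(OC)c1CCC(C)(C)O | intermediate
6 | 4-[3-(tert-butyldimethylsilyloxy)-3-methylbutyl]-3,5-dimethoxyphenyl N-isopropylcarbamate | COc1cc(OC(=O)NC(C)C)cc(OC)c1CCC(C)(C)O[Si](C)(C)C(C)(C)C | intermediate
7 | N-trimethylsilyl derivative of carbamate 6 (formed in the flask) | COc1cc(OC(=O)N(C(C)C)[Si](C)(C)C)cc(OC)c1CCC(C)(C)O[Si](C)(C)C(C)(C)C | intermediate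
8 | 2-lithio derivative of 7 (formed in the flask) | [Li]c1c(OC(=O)N(C(C)C)[Si](C)(C)C)cc(OC)c(CCC(C)(C)O[Si](C)(C)C(C)(C)C)c1OC | intermediate
9 | N,2-bis(trimethylsilyl) carbamate before hydrolytic work-up (formed in the flask) | C[Si](C)(C)c1c(OC(=O)N(C(C)C)[Si](C)(C)C)cc(OC)c(CCC(C)(C)O[Si](C)(C)C(C)(C)C)c1OC | intermediate
10 | 4-[3-(tert-butyldimethylsilyloxy)-3-methylbutyl]-3,5-dimethoxy-2-(trimethylsilyl)phenyl N-isopropylcarbamate | C[Si](C)(C)c1c(OC(=O)NC(C)C)cc(OC)c(CCC(C)(C)O[Si](C)(C)C(C)(C)C)c1OC | intermediate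
11 | 4-[3-(tert-butyldimethylsilyloxy)-3-methylbutyl]-3,5-dimethoxy-2-(trimethylsilyl)phenol (formed in the flask) | C[Si](C)(C)c1c(O)cc(OC)c(CCC(C)(C)O[Si](C)(C)C(C)(C)C)c1OC | intermediate
12 | 4-[3-(tert-butyldimethylsilyloxy)-3-methylbutyl]-3,5-dimethoxy-2-(trimethylsilyl)phenyl trifluoromethanesulfonate | C[Si](C)(C)c1c(OS(=O)(=O)C(F)(F)F)cc(OC)c(CCC(C)(C)O[Si](C)(C)C(C)(C)C)c1OC | intermediate
13 | 2,4-dihydroxyacetophenone | CC(=O)c1ccc(O)cc1O | starting material
14 | 2,4-bis(benzyloxy)acetophenone | CC(=O)c1ccc(OCc2ccccc2)cc1OCc1ccccc1 | intermediate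
15 | methyl 3-[2,4-bis(benzyloxy)phenyl]-3-oxopropanoate | COC(=O)CC(=O)c1ccc(OCc2ccccc2)cc1OCc1ccccc1 | intermediate
16 | methyl 3-[2,4-bis(benzyloxy)phenyl]-3-oxo-2-(phenyliodonio)propanoate ylide | COC(=O)[C-]([I+]c1ccccc1)C(=O)c1ccc(OCc2ccccc2)cc1OCc1ccccc1 | intermediate
17 | 4-[3-(tert-butyldimethylsilyloxy)-3-methylbutyl]-3,5-dimethoxybenzyne (formed in the flask) | COC1=C(CCC(C)(C)O[Si](C)(C)C(C)(C)C)C(OC)=CC#C1 | intermediate
18 | aryl anion/alkenyl(phenyl)iodonium zwitterion from O-arylation of 16 by 17 (formed in the flask) | COC(=O)C(=C(Oc1cc(OC)c(CCC(C)(C)O[Si](C)(C)C(C)(C)C)c(OC)[c-]1)c1ccc(OCc2ccccc2)cc1OCc1ccccc1)[I+]c1ccccc1 | intermediate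
19 | methyl 2-[2,4-bis(benzyloxy)phenyl]-5-[3-(tert-butyldimethylsilyloxy)-3-methylbutyl]-4,6-dimethoxybenzofuran-3-carboxylate | COC(=O)c1c(-c2ccc(OCc3ccccc3)cc2OCc2ccccc2)oc2cc(OC)c(CCC(C)(C)O[Si](C)(C)C(C)(C)C)c(OC)c12 | intermediate
20 | {2-[2,4-bis(benzyloxy)phenyl]-5-[3-(tert-butyldimethylsilyloxy)-3-methylbutyl]-4,6-dimethoxybenzofuran-3-yl}methanol | OCc1c(-c2ccc(OCc3ccccc3)cc2OCc2ccccc2)oc2cc(OC)c(CCC(C)(C)O[Si](C)(C)C(C)(C)C)c(OC)c12 | intermediate
21 | 2-[2,4-bis(benzyloxy)phenyl]-5-[3-(tert-butyldimethylsilyloxy)-3-methylbutyl]-4,6-dimethoxybenzofuran-3-carbaldehyde | O=Cc1c(-c2ccc(OCc3ccccc3)cc2OCc2ccccc2)oc2cc(OC)c(CCC(C)(C)O[Si](C)(C)C(C)(C)C)c(OC)c12 | intermediate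
22 | 2-[2,4-bis(benzyloxy)phenyl]-5-[3-(tert-butyldimethylsilyloxy)-3-methylbutyl]-4-hydroxy-6-methoxybenzofuran-3-carbaldehyde | O=Cc1c(-c2ccc(OCc3ccccc3)cc2OCc2ccccc2)oc2cc(OC)c(CCC(C)(C)O[Si](C)(C)C(C)(C)C)c(O)c12 | intermediate
23 | 5-[3-(tert-butyldimethylsilyloxy)-3-methylbutyl]-2-(2,4-dihydroxyphenyl)-4-hydroxy-6-methoxybenzofuran-3-carbaldehyde | O=Cc1c(-c2ccc(O)cc2O)oc2cc(OC)c(CCC(C)(C)O[Si](C)(C)C(C)(C)C)c(O)c12 | intermediate
24 | 2-(2,4-dihydroxyphenyl)-4-hydroxy-5-(3-hydroxy-3-methylbutyl)-6-methoxybenzofuran-3-carbaldehyde (ebenfuran V) | COc1cc2oc(-c3ccc(O)cc3O)c(C=O)c2c(O)c1CCC(C)(C)O | target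

## Step count and risks

Total step count: 16. Longest linear sequence: 13 (steps 1–7, 11–16); the ring-B branch (steps 8–10) joins at step 11.

**Step 11 (aryne annulation).** The orientation depends on the ylide adding through oxygen first. Carbon-first addition would reverse which aryne carbon takes oxygen, the ester oxygen could compete with the ketone oxygen, the aryl anion could be protonated by acetonitrile before ring closure, and the ylide could decompose faster than the aryne is released.
Fallback, setting out from carbamate 6 and ketone 14 and returning at ester 19: the furan would be closed from a phenol oxygen, which fixes O1–C7a from the start. Carbamate 6 would be cleaved (Et2NH, DBU, MeCN, 40 °C) to 4-[3-(tert-butyldimethylsilyloxy)-3-methylbutyl]-3,5-dimethoxyphenol F1. By symmetry F1 can only be iodinated at the carbon that becomes C3a (N-iodosuccinimide, CH2Cl2, 0 °C), giving 4-[3-(tert-butyldimethylsilyloxy)-3-methylbutyl]-2-iodo-3,5-dimethoxyphenol F2. Ketone 14 would be converted in one pot (LiN(i-Pr)2, ClP(O)(OEt)2, THF, −78 °C; then LiN(i-Pr)2, 2.2 equiv.) through diethyl 1-[2,4-bis(benzyloxy)phenyl]vinyl phosphate F3 into 2,4-bis(benzyloxy)-1-ethynylbenzene F4. Sonogashira coupling of F2 with F4 (PdCl2(PPh3)2, CuI, Et3N, rt to 50 °C) should give 2-{[2,4-bis(benzyloxy)phenyl]ethynyl}-4-[3-(tert-butyldimethylsilyloxy)-3-methylbutyl]-3,5-dimethoxyphenol F5. Oxidative cyclisation with methoxycarbonylation (PdI2, thiourea, CBr4, Cs2CO3, CO 1 atm, MeOH, 40 °C) should then deliver 19.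

**Step 14 (C4 demethylation).** Chelate activation across the peri positions may be too weak, giving no reaction. Forcing conditions could cleave the C6 ether or the benzyl ethers, or ionise the tertiary silyl ether with chroman closure.
Fallback, setting out from aldehyde 21 and returning at 23: the staged unveiling would be replaced by one boron-mediated global dealkylation. BCl3 (excess) with pentamethylbenzene as cation scavenger (CH2Cl2, −78 → −20 °C) should remove both benzyl groups and the methyl of the doubly flanked, carbonyl-proximal C4 ether, leaving the unhindered C6 ether. This bypasses 22 and step 15 and makes no compound outside the list (F0).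

**Step 15 (hydrogenolysis).** The formyl group (or its lactol tautomer with the 2'-hydroxyl) may be over-reduced to hydroxymethyl or methyl while the benzyl ethers are cleaved.
Fallback, setting out from 22 and returning at 23: debenzylation would be done without a reducing agent, by benzyl transfer to pentamethylbenzene with BCl3 (2.5 equiv., CH2Cl2, −78 °C). At that temperature the formyl group and the silyl ether should be unaffected; no compound outside the list is made (F0).

## Further compounds

F1 | step 11 | 4-[3-(tert-butyldimethylsilyloxy)-3-methylbutyl]-3,5-dimethoxyphenol | COc1cc(O)cc(OC)c1CCC(C)(C)O[Si](C)(C)C(C)(C)C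
F2 | step 11 | 4-[3-(tert-butyldimethylsilyloxy)-3-methylbutyl]-2-iodo-3,5-dimethoxyphenol | COc1cc(O)c(I)c(OC)c1CCC(C)(C)O[Si](C)(C)C(C)(C)C
F3 | step 11 | diethyl 1-[2,4-bis(benzyloxy)phenyl]vinyl phosphate | C=C(OP(=O)(OCC)OCC)c1ccc(OCc2ccccc2)cc1OCc1ccccc1
F4 | step 11 | 2,4-bis(benzyloxy)-1-ethynylbenzene | C#Cc1ccc(OCc2ccccc2)cc1OCc1ccccc1
F5 | step 11 | 2-{[2,4-bis(benzyloxy)phenyl]ethynyl}-4-[3-(tert-butyldimethylsilyloxy)-3-methylbutyl]-3,5-dimethoxyphenol | COc1cc(O)c(C#Cc2ccc(OCc3ccccc3)cc2OCc2ccccc2)c(OC)c1CCC(C)(C)O[Si](C)(C)C(C)(C)C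
F0 | step 14 | none | none
F0 | step 15 | none | none
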